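## Analysis of the target

- Target 23 is an achiral, fully unsaturated benzophenone. Its 2-hydroxy-1,4-naphthoquinone has the quinone ring C1–C4 and the benzenoid ring A (C4a–C8a), with a methyl group on C5, the ketone bridge on C6 and a hydroxyl on C7.
- The ketone joins C6 to C1' of ring B, a 2',4'-dihydroxyphenyl ring whose C6' carries a CH2 group bonded to C6 of a 4-hydroxy-2H-pyran-2-one.
- There is no stereocentre and no stereogenic double bond, so every problem is one of regiochemistry or functional-group tolerance.
- The sensitive groups are the hydroxyquinone (redox-active, open to nucleophiles), the pyranone lactone (opened by hard nucleophiles), the acidic CH2 between ring B and the pyranone, and five acidic hydroxyls that must stay masked until the end.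
- Three features make the synthesis hard. The diaryl ketone has four ortho substituents. Ring A is pentasubstituted with only C8 free. The quinone is unsymmetrical, with its hydroxyl on C2, next to the C1 carbonyl bonded to C8a and remote from the peri methyl group on C5.
- The strategy rests on the chain C1(=O)–C2(OH)–C3(H)–C4(=O). With C2 taken out, C1, C3, C4, C4a and C8a form the five-membered ring of a 1-indanone whose carbonyl carbon is C1, so C2 can be put back as a dihalocarbene carbon between the carbonyl carbon and its alpha carbon.
- The halogen that arrives with C2 marks it for oxygen and leaves C4, para to the new naphthol oxygen, to be oxidised. The position of the indanone carbonyl therefore decides where the hydroxyl stands relative to the C5 methyl group.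

## Retrosynthetic reasoning

**23 to 22.** The last operation only removes protecting groups: the four O–CH3 bonds of 22 (three aryl ethers and the vinylogous ester ether on the pyranone) are cut. Methyl is used on every oxygen because it survives radical bromination, acylium ions, alkoxide, a carbene and a radical oxidant, and one Lewis-acid operation can remove all four. The forward step must free four hydroxyls without opening the lactone or reducing the quinone.

**22 to 21.** The C2–O bond is traced back to a C2–Br bond. Bromine makes C2 the only carbon where conjugate addition of an oxygen nucleophile can be followed by loss of a leaving group, so the hydroxyl cannot end up on C3. The oxygen pattern of the quinone is thereby reduced to the position of one halogen.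

**21 to 20.** The C4=O bond is removed: 21 is the para-quinone of 2-bromo-1-naphthol 20. C4 is the only free position para to the naphthol oxygen and C2 is blocked, so the oxidation has no regiochemical choice. It must only tolerate the methyl ethers and the lactone.

**20 to 15 and 16.** The bonds C1–C2 and C2–C3 are cut and the carbon between them is removed together with its bromine. What remains is silyl enol ether 15 of a 1-indanone, and the missing carbon is dibromocarbene 17 from bromoform 16. The cut is made here because it removes the whole problem of the oxygenated ring at once: no 1,2,4-trioxygenated naphthalene has to be assembled or differentiated. Forward, 17 must add only to the enol ether, and adduct 18 must open to bromonaphthalenone 19 and aromatise.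

**15 to 14.** The O–Si bond is cut. Indanone 14 has a single enolisable carbon, so the enol ether forms without a regiochemical question.

**14 to 12 and 4.** The bond between the ketone carbon and C1' of ring B is cut. It is cut on the ring B side because C1' of 4 is activated by an ortho and a para methoxy group, whereas the ring A carbon is flanked on both sides and sits on a deactivated ring. The acyl carbon therefore comes from ring A as acid 12, activated as mixed anhydride 13. This step joins the two halves and brings in the finished pyranone.

**12 to 11.** The C5–CO2H bond (indanone numbering) is replaced by C5–Br. The carboxyl group is introduced only at this point because a bromine at C5 helps the preceding ring closure, while a carboxyl there would deactivate the attacking carbon.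

**11 to 10.** The C1–C7a bond of the indanone is cut to give 3-arylpropanoic acid 10. Only one ortho position is open and it is para to bromine, so the closure can go only one way.

**10 to 6 and 7.** The acid chain is cut next to the benzylic carbon, giving aldehyde 6 and Meldrum's acid 7. The forward reductive alkylation via 8 and 9 must leave the aryl bromide alone, which rules out hydrogenation of a cinnamate.

**6 to 5.** The formyl–aryl bond is cut. Compound 5 already carries methoxy, bromine and methyl on three adjacent carbons, the pattern that is hardest to build, and its methoxy group directs the electrophile to the para position.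

**4 to 2 and 3.** The CH2–aryl bond is cut, so that ring B comes from boronic acid 3 and the pyranone with its CH2 from bromide 2. This avoids building the lactone on an arylacetic acid and methylating it afterwards.

**2 to 1.** The C–Br bond is cut; 1 already contains the lactone and the methyl ether.

## Alternatives that were turned down

**Alternative 1:** Both bonds at the adjacent ring B carbons C1' and C6' are cut at once, the C1'–carbonyl bond and the C6'–CH2 bond.
- Forward key step: a fluoride source unmasks the strained triple bond of silyl triflate A2. The enolate of naphthyl beta-keto ester A3 adds at the aryne carbon remote from the methoxy group, the aryl anion attacks the ketone, and the four-membered alkoxide fragments to ketone ester A1.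
- For it: the crowded ketone is made by an intramolecular acyl shift, the methoxy group of the aryne fixes the regiochemistry, the acetate arm is the handle for the pyranone, and the pyranone never meets a carbene or an alkoxide.
- Against it: A3 must already hold all oxygens of the quinone ring in differentiated form, so the placing of the C2 oxygen relative to the C5 methyl group is only moved into the synthesis of A3. The ketone of A3 is flanked by methyl and methoxy, so closure of the four-membered ring is slow and plain alpha-arylation after protonation of the aryl anion is the expected leak. The pyranone and an oxidative unmasking of the quinone still follow.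
- Comparison: Alternative 1 is stronger for the ketone and for the safety of the pyranone. The chosen route offers a key step that sets the quinone regiochemistry by construction and starts ring A from the simple anisole 5.

**Alternative 2:** The oxygenated ring is cut into a carbene carbon (C4), one carbonyl ligand (C1) and an alkyne (C2 and C3).
- Forward key step: the zerovalent chromium carbene complex A5 and alkynylboronate A6 combine in a Dötz benzannulation to give naphthol boronate A4.
- For it: all three oxygen positions are fixed in one step, since the boron ends next to the new phenol and can be oxidised to hydroxyl under mild conditions. No nucleophile has to displace a halide on a quinone. On this point it is as strong as or stronger than the chosen route.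
- Against it: the carbene complex is stoichiometric in a toxic metal. Its carbene carbon sits on an aryl carbon next to the methyl group, and ortho-substituted aryl carbenes are the ones that react slowly or divert to five- and four-membered rings. Making A5 needs an aryl anion on a ring that carries an ester. The ketone must then be made from the doubly flanked ester of A4 beside a free naphthol and a boronate, and ring B and the pyranone all come after the key step.
- Comparison: the chosen route offers a metal-free key step on the complete carbon skeleton, with three operations after it.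

**Alternative 3:** Ring B is cut at C1'–C2' and C5'–C6'.
- Forward key step: naphthyl ynone A8 and silyloxy diene A9 undergo a Diels–Alder reaction, and 1,4-elimination of one methoxy group as the alcohol aromatises the adduct to A7.
- For it: the ketone with four ortho substituents comes from a linear ynone, so no crowded bond is made between two finished arenes, and diene polarity fixes the regiochemistry. For the ketone this is the stronger plan.
- Against it: like Alternative 1 it needs the fully oxygenated naphthalene first. The alkyne is disubstituted and carries a bulky aroyl group, which slows the cycloaddition and favours simple conjugate addition of the diene. A7 still lacks four carbons of the pyranone and has a free phenol, so several steps follow next to a ketone.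
- Comparison: the chosen route offers the shorter sequence, because ring B with the pyranone (4) is made in two steps and joined to ring A in one.

Key step: step 9

Assumption: 1, 3, 5, 7 and 16 are taken as purchasable, and the hydroxyquinone and hydroxypyranone are treated in the tautomeric forms drawn for the target.

## Route

**Step 1**
Reactants: 1 4-methoxy-6-methyl-2H-pyran-2-one
Product: 2 6-(bromomethyl)-4-methoxy-2H-pyran-2-one
Conditions: NBS, (PhCO2)2 (cat.), PhCF3, reflux
Reagents that add atoms: N-bromosuccinimide, O=C1CCC(=O)N1Br
Why: Wohl–Ziegler bromination; hydrogen abstraction from the C6 methyl gives a radical delocalised over the pyranone diene, and the low steady concentration of bromine in a non-polar solvent suppresses ionic bromination at C3.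

**Step 2**
Reactants: 2 6-(bromomethyl)-4-methoxy-2H-pyran-2-one; 3 3,5-dimethoxyphenylboronic acid
Product: 4 6-(3,5-dimethoxybenzyl)-4-methoxy-2H-pyran-2-one
Conditions: Pd(PPh3)4 (5 mol %), K2CO3, toluene/H2O, 80 °C
Reagents that add atoms: none
Why: Suzuki–Miyaura coupling of an allylic, benzylic-type bromide; oxidative addition to zerovalent palladium is fast at the activated C–Br bond, there is no beta hydrogen to eliminate, and the mild carbonate base should leave the methoxypyranone intact.

**Step 3**
Reactants: 5 2-bromo-1-methoxy-3-methylbenzene
Product: 6 3-bromo-4-methoxy-2-methylbenzaldehyde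
Conditions: Cl2CHOMe, TiCl4, CH2Cl2, −10 → 0 °C; then H2O
Reagents that add atoms: dichloromethyl methyl ether, COC(Cl)Cl; water, O
Why: Rieche formylation; the methoxy group directs para, to the carbon that is also ortho to the methyl group, while its own free ortho position is shielded because the flanking bromine turns the O-methyl group towards it.

**Step 4**
Reactants: 6 3-bromo-4-methoxy-2-methylbenzaldehyde; 7 Meldrum's acid (2,2-dimethyl-1,3-dioxane-4,6-dione)
Product: 10 3-(3-bromo-4-methoxy-2-methylphenyl)propanoic acid, via arylidene Meldrum's acid 8 (not isolated), via benzyl Meldrum's acid 9 (not isolated)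
Conditions: HCO2H/Et3N (5:2), 100 °C; then aq. HCl
Reagents that add atoms: none
Why: Knoevenagel condensation gives 8, formate transfers hydride to this doubly activated alkene to give 9, and the water from the condensation opens the dioxanedione, which loses acetone and CO2 at 100 °C. This reductive alkylation of Meldrum's acid does not touch the aryl bromide, which hydrogenation of a cinnamate would endanger.

**Step 5**
Reactants: 10 3-(3-bromo-4-methoxy-2-methylphenyl)propanoic acid
Product: 11 5-bromo-6-methoxy-4-methyl-2,3-dihydro-1H-inden-1-one
Conditions: TfOH, 0 °C → rt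
Reagents that add atoms: none
Why: Intramolecular Friedel–Crafts acylation through the acylium ion; only one ortho position is free and it is para to bromine, a para-directing substituent, as in the closure of related 3-(3-halo-4-methoxyphenyl)propanoic acids to 5-halo-6-methoxy-1-indanones.

**Step 6**
Reactants: 11 5-bromo-6-methoxy-4-methyl-2,3-dihydro-1H-inden-1-one
Product: 12 6-methoxy-4-methyl-1-oxo-2,3-dihydro-1H-indene-5-carboxylic acid
Conditions: Pd(OAc)2 (5 mol %), Xantphos, CO (3 bar), H2O, Et3N, 1,4-dioxane, 100 °C; then aq. HCl
Reagents that add atoms: carbon monoxide, [C-]#[O+]; water, O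
Why: Palladium-catalysed hydroxycarbonylation; oxidative addition at the C–Br bond (activated by the para ketone), CO insertion and hydrolysis of the acylpalladium species by water. The wide-bite-angle diphosphine is chosen for ortho-substituted aryl bromides, and the free acid is obtained directly so that no hindered ester has to be saponified.

**Step 7**
Reactants: 12 6-methoxy-4-methyl-1-oxo-2,3-dihydro-1H-indene-5-carboxylic acid; 4 6-(3,5-dimethoxybenzyl)-4-methoxy-2H-pyran-2-one
Product: 14 6-[3,5-dimethoxy-2-(6-methoxy-4-methyl-1-oxo-2,3-dihydro-1H-indene-5-carbonyl)benzyl]-4-methoxy-2H-pyran-2-one, via mixed trifluoroacetic anhydride 13 (not isolated)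
Conditions: (CF3CO)2O, TfOH (cat.), CH2Cl2, 0 °C → rt
Reagents that add atoms: none
Why: Friedel–Crafts acylation through mixed anhydride 13; the 2,6-disubstituted aroyl group ionises readily to an acylium ion, which should attack 4 at the ring carbon ortho to the CH2 group and para to a methoxy group, the usual site in 3,5-dimethoxybenzyl compounds, rather than between the two methoxy groups or at the much less nucleophilic pyranone C3. No metal halide Lewis acid is present, so the methoxy groups ortho to the new ketone should not be cleaved.

**Step 8**
Reactants: 14 6-[3,5-dimethoxy-2-(6-methoxy-4-methyl-1-oxo-2,3-dihydro-1H-indene-5-carbonyl)benzyl]-4-methoxy-2H-pyran-2-one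
Product: 15 6-{3,5-dimethoxy-2-[5-methoxy-7-methyl-3-(trimethylsilyloxy)-1H-indene-6-carbonyl]benzyl}-4-methoxy-2H-pyran-2-one
Conditions: TMSOTf (1.2 equiv), Et3N, CH2Cl2, −20 → 0 °C; non-aqueous work-up, used crude
Reagents that add atoms: trimethylsilyl trifluoromethanesulfonate, C[Si](C)(C)OS(=O)(=O)C(F)(F)F
Why: Soft enolisation; the indanone carbonyl is silylated on oxygen and Et3N removes one of its only alpha hydrogens. The diaryl ketone cannot enolise and the lactone carbonyl is far less basic, so a slight excess of reagent should be selective.

**Step 9**
Reactants: 15 6-{3,5-dimethoxy-2-[5-methoxy-7-methyl-3-(trimethylsilyloxy)-1H-indene-6-carbonyl]benzyl}-4-methoxy-2H-pyran-2-one; 16 bromoform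
Product: 20 6-[2-(6-bromo-5-hydroxy-3-methoxy-1-methylnaphthalene-2-carbonyl)-3,5-dimethoxybenzyl]-4-methoxy-2H-pyran-2-one, via dibromocarbene 17 (not isolated), via dibromocyclopropane 18 (not isolated), via bromonaphthalenone 19 (not isolated)
Conditions: 16 (1.5 equiv), KOtBu (3 equiv, added in portions), toluene/hexane, −30 °C → rt; then 1 M HCl
Reagents that add atoms: none
Why: Alpha-elimination of HBr from 16 by KOtBu gives carbene 17, which adds as an electrophile to the enol ether double bond of 15, the most electron-rich alkene present, to give the cis-fused dibromo(silyloxy)cyclopropane 18. One bromide then leaves while the cyclopropane bond shared with the five-membered ring opens in a disrotatory two-electron electrocyclic process pushed by the silyloxy oxygen; loss of the silyl group from the oxocarbenium ion gives 19, which tautomerises at once to the aromatic naphthol, set free from its potassium salt on acidification. The closest known reaction type is the dihalocarbene ring expansion of cyclic silyl enol ethers to 2-halo enones and of 1-indanone silyl enol ethers to 2-halo-1-naphthols. The six-membered ring is closed by ring enlargement and not by cyclisation of a chain: the carbene carbon becomes C2 and forms C1–C2 and C2–C3 while the old C1–C3 bond breaks. No stereocentre remains, since the two ring-fusion centres of 18 can only be cis and both are destroyed on opening. Regiochemistry needs no control, because 14 had a single enolisable carbon and the bromine must sit on the inserted carbon. The selectivity needed is chemoselectivity for the enol ether over the pyranone double bonds, which the lactone carbonyl deactivates, and over the methoxyarenes, which do not add dihalocarbenes; the acidic CH2 between ring B and the pyranone is protected kinetically by adding the alkoxide slowly to an excess of the much more acidic 16 at low temperature.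

**Step 10**
Reactants: 20 6-[2-(6-bromo-5-hydroxy-3-methoxy-1-methylnaphthalene-2-carbonyl)-3,5-dimethoxybenzyl]-4-methoxy-2H-pyran-2-one
Product: 21 6-[2-(6-bromo-3-methoxy-1-methyl-5,8-dioxo-5,8-dihydronaphthalene-2-carbonyl)-3,5-dimethoxybenzyl]-4-methoxy-2H-pyran-2-one
Conditions: K2NO(SO3)2 (2.5 equiv), KH2PO4, acetone/H2O, rt
Reagents that add atoms: potassium nitrosodisulfonate, [K+].[K+].[O]N(S(=O)(=O)[O-])S(=O)(=O)[O-]
Why: Teuber oxidation; the nitroxyl radical removes the phenolic hydrogen, a second equivalent couples at C4, the only free position para to the oxygen, and loss of the imidodisulfonate gives the para-quinone. C2 is blocked by bromine so no ortho-quinone can form, and the buffered neutral medium should spare the lactone and the ethers.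

**Step 11**
Reactants: 21 6-[2-(6-bromo-3-methoxy-1-methyl-5,8-dioxo-5,8-dihydronaphthalene-2-carbonyl)-3,5-dimethoxybenzyl]-4-methoxy-2H-pyran-2-one
Product: 22 6-[2-(6-hydroxy-3-methoxy-1-methyl-5,8-dioxo-5,8-dihydronaphthalene-2-carbonyl)-3,5-dimethoxybenzyl]-4-methoxy-2H-pyran-2-one
Conditions: KOH (0.2 M aq., 3 equiv), THF, 0 °C, short contact; then 1 M HCl
Reagents that add atoms: potassium hydroxide, [K+].[OH-]
Why: Addition–elimination on a halogenated quinone; hydroxide adds in conjugate fashion at C2, bromide leaves, and the product is withdrawn as its stable vinylogous carboxylate. Addition at C3 is reversible and has no leaving group, so the oxygen stays on the carbon that carried bromine; dilute base at 0 °C is used so that the quinone, the most electrophilic site, reacts before the lactone.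

**Step 12**
Reactants: 22 6-[2-(6-hydroxy-3-methoxy-1-methyl-5,8-dioxo-5,8-dihydronaphthalene-2-carbonyl)-3,5-dimethoxybenzyl]-4-methoxy-2H-pyran-2-one
Product: 23 6-[2-(3,6-dihydroxy-1-methyl-5,8-dioxo-5,8-dihydronaphthalene-2-carbonyl)-3,5-dihydroxybenzyl]-4-hydroxy-2H-pyran-2-one
Conditions: BBr3 (excess), CH2Cl2, −78 °C → rt; then H2O
Reagents that add atoms: none
Why: Lewis-acid ether cleavage; BBr3 binds each ether oxygen and the pyranone carbonyl (which turns the 4-methoxy group into the methyl ether of a pyrylium-like vinylogous ester), and bromide removes the methyl groups by SN2, the ethers ortho to the diaryl ketone first through chelation. Aqueous work-up hydrolyses the borates to the free hydroxyls of 23.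

## Compound list

1 | 4-methoxy-6-methyl-2H-pyran-2-one | Cc1cc(OC)cc(=O)o1 | starting material
2 | 6-(bromomethyl)-4-methoxy-2H-pyran-2-one | BrCc1cc(OC)cc(=O)o1 | intermediate
3 | 3,5-dimethoxyphenylboronic acid | COc1cc(OC)cc(B(O)O)c1 | starting material
4 | 6-(3,5-dimethoxybenzyl)-4-methoxy-2H-pyran-2-one | COc1cc(Cc2cc(OC)cc(=O)o2)cc(OC)c1 | intermediate
5 | 2-bromo-1-methoxy-3-methylbenzene | COc1cccc(C)c1Br | starting material
6 | 3-bromo-4-methoxy-2-methylbenzaldehyde | COc1ccc(C=O)c(C)c1Br | intermediate
7 | Meldrum's acid (2,2-dimethyl-1,3-dioxane-4,6-dione) | CC1(C)OC(=O)CC(=O)O1 | starting material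
8 | 5-(3-bromo-4-methoxy-2-methylbenzylidene)-2,2-dimethyl-1,3-dioxane-4,6-dione | COc1ccc(C=C2C(=O)OC(C)(C)OC2=O)c(C)c1Br | intermediate
9 | 5-(3-bromo-4-methoxy-2-methylbenzyl)-2,2-dimethyl-1,3-dioxane-4,6-dione | COc1ccc(CC2C(=O)OC(C)(C)OC2=O)c(C)c1Br | intermediate
10 | 3-(3-bromo-4-methoxy-2-methylphenyl)propanoic acid | COc1ccc(CCC(=O)O)c(C)c1Br | intermediate
11 | 5-bromo-6-methoxy-4-methyl-2,3-dihydro-1H-inden-1-one | COc1cc2C(=O)CCc2c(C)c1Br | intermediate
12 | 6-methoxy-4-methyl-1-oxo-2,3-dihydro-1H-indene-5-carboxylic acid | COc1cc2C(=O)CCc2c(C)c1C(=O)O | intermediate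
13 | 6-methoxy-4-methyl-1-oxo-2,3-dihydro-1H-indene-5-carboxylic trifluoroacetic anhydride | COc1cc2C(=O)CCc2c(C)c1C(=O)OC(=O)C(F)(F)F | intermediate
14 | 6-[3,5-dimethoxy-2-(6-methoxy-4-methyl-1-oxo-2,3-dihydro-1H-indene-5-carbonyl)benzyl]-4-methoxy-2H-pyran-2-one | COc1cc2C(=O)CCc2c(C)c1C(=O)c1c(OC)cc(OC)cc1Cc1cc(OC)cc(=O)o1 | intermediate
15 | 6-{3,5-dimethoxy-2-[5-methoxy-7-methyl-3-(trimethylsilyloxy)-1H-indene-6-carbonyl]benzyl}-4-methoxy-2H-pyran-2-one | C[Si](C)(C)OC1=CCc2c1cc(OC)c(C(=O)c1c(OC)cc(OC)cc1Cc1cc(OC)cc(=O)o1)c2C | intermediate
16 | bromoform | BrC(Br)Br | starting material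
17 | dibromocarbene | Br[C]Br | intermediate
18 | CBr2 adduct of 15 across the enol ether double bond: 6-{2-[1,1-dibromo-3-methoxy-5-methyl-1a-(trimethylsilyloxy)-1,1a,6,6a-tetrahydrocyclopropa[a]indene-4-carbonyl]-3,5-dimethoxybenzyl}-4-methoxy-2H-pyran-2-one (racemic; ring fusion necessarily cis) | C[Si](C)(C)OC12C(Cc3c1cc(OC)c(C(=O)c1c(OC)cc(OC)cc1Cc1cc(OC)cc(=O)o1)c3C)C2(Br)Br | intermediate
19 | 6-[2-(6-bromo-3-methoxy-1-methyl-5-oxo-5,8-dihydronaphthalene-2-carbonyl)-3,5-dimethoxybenzyl]-4-methoxy-2H-pyran-2-one | O=C1C(Br)=CCc2c1cc(OC)c(C(=O)c1c(OC)cc(OC)cc1Cc1cc(OC)cc(=O)o1)c2C | intermediate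
20 | 6-[2-(6-bromo-5-hydroxy-3-methoxy-1-methylnaphthalene-2-carbonyl)-3,5-dimethoxybenzyl]-4-methoxy-2H-pyran-2-one | Oc1c(Br)ccc2c(C)c(C(=O)c3c(OC)cc(OC)cc3Cc3cc(OC)cc(=O)o3)c(OC)cc12 | intermediate
21 | 6-[2-(6-bromo-3-methoxy-1-methyl-5,8-dioxo-5,8-dihydronaphthalene-2-carbonyl)-3,5-dimethoxybenzyl]-4-methoxy-2H-pyran-2-one | O=C1C(Br)=CC(=O)c2c1cc(OC)c(C(=O)c1c(OC)cc(OC)cc1Cc1cc(OC)cc(=O)o1)c2C | intermediate
22 | 6-[2-(6-hydroxy-3-methoxy-1-methyl-5,8-dioxo-5,8-dihydronaphthalene-2-carbonyl)-3,5-dimethoxybenzyl]-4-methoxy-2H-pyran-2-one | O=C1C(O)=CC(=O)c2c1cc(OC)c(C(=O)c1c(OC)cc(OC)cc1Cc1cc(OC)cc(=O)o1)c2C | intermediate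
23 | 6-[2-(3,6-dihydroxy-1-methyl-5,8-dioxo-5,8-dihydronaphthalene-2-carbonyl)-3,5-dihydroxybenzyl]-4-hydroxy-2H-pyran-2-one | Cc1c(C(=O)c2c(O)cc(O)cc2Cc2cc(O)cc(=O)o2)c(O)cc2c1C(=O)C=C(O)C2=O | target

## Step count and least certain steps

Total: 12 steps. Longest linear sequence: 10 steps (steps 3 to 12, from 5); steps 1 and 2 run in parallel and deliver 4.

**Step 9 (key step).**
- What may go wrong: deprotonation of the acidic CH2 between ring B and the pyranone by tert-butoxide, followed by carbene capture there or aldol-type closure onto the diaryl ketone; cleavage of the Si–O bond by the alkoxide before cyclopropanation; and further attack of excess carbene on the naphthoxide. All three stem from the strong base needed to make the carbene. A neutral carbene source (thermolysis of PhHgCBr3) would be the first change of conditions.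
- Fallback, base-free and stepwise, from 15 back to 20: Simmons–Smith cyclopropanation of 15 (Et2Zn, CH2I2, CH2Cl2, 0 °C) should give the silyloxycyclopropane F1. One-electron oxidation with FeCl3 in DMF should open the bond shared by the two rings to the ring-enlarged 3-chloro ketone F2. NaOAc in warm MeOH should eliminate HCl and let the dienone aromatise to the naphthol F3. Ortho-selective bromination (NBS, catalytic i-Pr2NH, CH2Cl2, −78 °C), helped by the peri methyl group that shields C4, should return to 20.

**Step 12.**
- What may go wrong: incomplete cleavage of the pyranone methyl ether, whose oxygen is a poor Lewis base, while the aryl ethers are already gone; and acid-promoted condensation between pyranone C5 and the diaryl ketone on prolonged exposure.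
- Fallback, from 22 to 23 in two stages with a different mechanism for the last ether: BBr3 at low temperature is stopped after the three aryl ethers, giving the pyranone methyl ether F4. This vinylogous methyl ester is then dealkylated by chloride in an SN2 reaction at the methyl group (LiCl, DMF, 120 °C), as for methyl esters, giving 23.

**Step 11.**
- What may go wrong: opening of the methoxypyranone lactone by hydroxide in competition with substitution at the quinone.
- Fallback, from 21 to 23 with the order of the last two operations reversed: BBr3 first converts 21 into the bromoquinone pentol F5, in which the pyranone is a 4-hydroxypyranone whose anion resists hydroxide. Aqueous NaOH at rt followed by acid then replaces bromine by hydroxyl and gives 23. The price is a slower substitution, because the C7 phenoxide donates into the C4 carbonyl.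

**Step 6.**
- What may go wrong: slow oxidative addition and CO insertion at a C–Br bond flanked by methyl and methoxy, so that reductive loss of bromine or stalling competes.
- Fallback, from 11 to 12 through an aryllithium: ketalisation (ethylene glycol, TsOH, toluene, water removal) should give the dioxolane F6. Bromine–lithium exchange (n-BuLi, THF, −78 °C) and quenching with CO2 should give the ketal acid F7, and aqueous HCl in THF should release the ketone to give 12.

## Further compounds

F1 | step 9 | 6-{3,5-dimethoxy-2-[3-methoxy-5-methyl-1a-(trimethylsilyloxy)-1,1a,6,6a-tetrahydrocyclopropa[a]indene-4-carbonyl]benzyl}-4-methoxy-2H-pyran-2-one (racemic, cis-fused) | C[Si](C)(C)OC12CC1Cc1c2cc(OC)c(C(=O)c2c(OC)cc(OC)cc2Cc2cc(OC)cc(=O)o2)c1C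
F2 | step 9 | 6-[2-(7-chloro-3-methoxy-1-methyl-5-oxo-5,6,7,8-tetrahydronaphthalene-2-carbonyl)-3,5-dimethoxybenzyl]-4-methoxy-2H-pyran-2-one (racemic) | O=C1CC(Cl)Cc2c1cc(OC)c(C(=O)c1c(OC)cc(OC)cc1Cc1cc(OC)cc(=O)o1)c2C
F3 | step 9 | 6-[2-(5-hydroxy-3-methoxy-1-methylnaphthalene-2-carbonyl)-3,5-dimethoxybenzyl]-4-methoxy-2H-pyran-2-one | Oc1cccc2c(C)c(C(=O)c3c(OC)cc(OC)cc3Cc3cc(OC)cc(=O)o3)c(OC)cc12
F4 | step 12 | 6-[2-(3,6-dihydroxy-1-methyl-5,8-dioxo-5,8-dihydronaphthalene-2-carbonyl)-3,5-dihydroxybenzyl]-4-methoxy-2H-pyran-2-one | Cc1c(C(=O)c2c(O)cc(O)cc2Cc2cc(OC)cc(=O)o2)c(O)cc2c1C(=O)C=C(O)C2=O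
F5 | step 11 | 6-[2-(6-bromo-3-hydroxy-1-methyl-5,8-dioxo-5,8-dihydronaphthalene-2-carbonyl)-3,5-dihydroxybenzyl]-4-hydroxy-2H-pyran-2-one | Cc1c(C(=O)c2c(O)cc(O)cc2Cc2cc(O)cc(=O)o2)c(O)cc2c1C(=O)C=C(Br)C2=O
F6 | step 6 | 5'-bromo-6'-methoxy-4'-methyl-2',3'-dihydrospiro[1,3-dioxolane-2,1'-indene] | COc1cc2c(CCC23OCCO3)c(C)c1Br
F7 | step 6 | 6'-methoxy-4'-methyl-2',3'-dihydrospiro[1,3-dioxolane-2,1'-indene]-5'-carboxylic acid | COc1cc2c(CCC23OCCO3)c(C)c1C(=O)O
A1 | alternative 1 | methyl 2-[3,5-dimethoxy-2-(3,5,6,8-tetramethoxy-1-methylnaphthalene-2-carbonyl)phenyl]acetate | COC(=O)Cc1cc(OC)cc(OC)c1C(=O)c1c(C)c2c(OC)cc(OC)c(OC)c2cc1OC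
A2 | alternative 1 | 3,5-dimethoxy-2-(trimethylsilyl)phenyl trifluoromethanesulfonate | COc1cc(OC)c([Si](C)(C)C)c(OS(=O)(=O)C(F)(F)F)c1
A3 | alternative 1 | methyl 3-oxo-3-(3,5,6,8-tetramethoxy-1-methylnaphthalen-2-yl)propanoate | COC(=O)CC(=O)c1c(C)c2c(OC)cc(OC)c(OC)c2cc1OC
A4 | alternative 2 | methyl 5-hydroxy-3,8-dimethoxy-1-methyl-6-(4,4,5,5-tetramethyl-1,3,2-dioxaborolan-2-yl)naphthalene-2-carboxylate | COC(=O)c1c(C)c2c(OC)cc(B3OC(C)(C)C(C)(C)O3)c(O)c2cc1OC
A5 | alternative 2 | pentacarbonyl{methoxy[4-methoxy-3-(methoxycarbonyl)-2-methylphenyl]methylidene}chromium, (CO)5Cr=C(OMe)Ar | COC(c1ccc(OC)c(C(=O)OC)c1C)=[Cr](=C=O)(=C=O)(=C=O)(=C=O)=C=O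
A6 | alternative 2 | 2-ethynyl-4,4,5,5-tetramethyl-1,3,2-dioxaborolane | C#CB1OC(C)(C)C(C)(C)O1
A7 | alternative 3 | [2-(2,2-diethoxyethyl)-4-hydroxy-6-methoxyphenyl](3,5,6,8-tetramethoxy-1-methylnaphthalen-2-yl)methanone | CCOC(OCC)Cc1cc(O)cc(OC)c1C(=O)c1c(C)c2c(OC)cc(OC)c(OC)c2cc1OC
A8 | alternative 3 | 5,5-diethoxy-1-(3,5,6,8-tetramethoxy-1-methylnaphthalen-2-yl)pent-2-yn-1-one | CCOC(OCC)CC#CC(=O)c1c(C)c2c(OC)cc(OC)c(OC)c2cc1OC
A9 | alternative 3 | 1,1-dimethoxy-3-(trimethylsilyloxy)buta-1,3-diene | COC(OC)=CC(=C)O[Si](C)(C)C
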